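**Plan**

- Labels and enabling feature: ring C1 (bears the side chain), C2 (OH), C3H2, C4(CH3)=C5, C6H2, C7=C8 (its formyl carbon is called C8'), C9 (its formyl carbon is C10); side chain C11 (CH) with C18 (CH2OAc) and the homoprenyl group. In the nine-membered ring the carbinol carbon C2 sits next to C3, the allylic CH2 of the E-C4(CH3)=C5 alkene, so C2 can react as an acyl-anion equivalent (a nitronate) with an allyl cation spread over C3–C4–C5.
- Retrosynthetic cuts: both CHO groups back to silyl-protected CH2OH and C2–OH back to C2=O and C2–NO2; ring bond C2–C3; C1–C11 (Michael addition); C1=C2 (Henry reaction); C7=C8 (aldol condensation) and C9–C1 (conjugate addition), both on a butenolide; C4=C5 (Wittig reaction).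
- Forward order: the C3–C7 aldehyde and the homoprenyl aldehyde are made separately; dithiane (C1), a chiral butenolide (C8', C8, C9, C10) and the C3–C7 aldehyde are joined in one flask; nitromethane (C2) and the homoprenyl aldehyde (C11, C18) extend the chain; the only ring closes late at C2–C3.
- Stereochemistry: C9 from the (5R)-menthyloxybutenolide (addition anti to the acetal oxygen); C11 and C1 from the (R)-diphenylprolinol silyl ether catalyst (syn Michael adduct); C2 from hydride addition to the ring ketone anti to the C1 side chain; E-C4=C5 from the stabilised ylide; C7=C8 from E1cB elimination to the E-alkylidene lactone, which is the ring-cis geometry.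

Key step: step 18

Remark: the two nitro epimers at C2 formed in step 18 are carried together, because C2 becomes a carbonyl carbon in step 19.
Abbreviations: TBS-oxy = tert-butyl(dimethyl)silyloxy; PMB = 4-methoxybenzyl; Men = (1R,2S,5R)-5-methyl-2-(propan-2-yl)cyclohexyl, from (−)-menthol.

**Route**

Step 1
Reactants: 1 5-bromo-2-methylpent-2-ene; 2 oxirane
Product: 4 6-methylhept-5-en-1-ol, via Grignard reagent 3 (not isolated)
Conditions: Mg, THF, reflux; then 2, CuI (10 mol%), −30 → 0 °C; H2O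
Reagents that add atoms: none
Why: Copper-catalysed ring opening of oxirane by the homoprenyl Grignard reagent is the standard two-carbon homologation of an alkyl halide to a primary alcohol and leaves the trisubstituted alkene alone.

Step 2
Reactants: 4 6-methylhept-5-en-1-ol
Product: 5 6-methylhept-5-enal
Conditions: TEMPO (10 mol%), PhI(OAc)2 (1.1 equiv), CH2Cl2, rt
Reagents that add atoms: none
Why: TEMPO (oxoammonium) oxidation of a primary alcohol stops at the aldehyde and does not attack the electron-rich alkene.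

Step 3
Reactants: 6 3-(TBS-oxy)propanal; 7 ethyl 2-(triphenylphosphoranylidene)propanoate
Product: 8 ethyl (2E)-2-methyl-5-(TBS-oxy)pent-2-enoate
Conditions: CH2Cl2, rt
Reagents that add atoms: none
Why: The Wittig reaction of a stabilised α-methyl ylide gives the trisubstituted enoate with the E geometry that is kept as the C4=C5 alkene.

Step 4
Reactants: 8 ethyl (2E)-2-methyl-5-(TBS-oxy)pent-2-enoate
Product: 9 (2E)-2-methyl-5-(TBS-oxy)pent-2-en-1-ol
Conditions: iBu2AlH (2.2 equiv), CH2Cl2, −78 °C; aq potassium sodium tartrate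
Reagents that add atoms: none
Why: 1,2-Reduction of the enoate by the aluminium hydride at low temperature gives the allylic alcohol (the later C3–OH) without touching the alkene geometry.

Step 5
Reactants: 9 (2E)-2-methyl-5-(TBS-oxy)pent-2-en-1-ol
Product: 10 (3E)-4-methyl-5-(PMB-oxy)pent-3-en-1-yl TBS ether
Conditions: NaH, PMBCl, Bu4NI (cat.), THF–DMF, 0 °C → rt
Reagents that add atoms: 4-methoxybenzyl chloride, COc1ccc(CCl)cc1
Why: Williamson etherification protects the C3 oxygen as an ether that survives hydride, enolate and fluoride steps and can later be removed oxidatively.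

Step 6
Reactants: 10 (3E)-4-methyl-5-(PMB-oxy)pent-3-en-1-yl TBS ether
Product: 11 (3E)-4-methyl-5-(PMB-oxy)pent-3-en-1-ol
Conditions: Bu4NF, THF, 0 °C → rt
Reagents that add atoms: none
Why: Fluoride-mediated desilylation frees the primary alcohol while the benzyl-type ether is inert.

Step 7
Reactants: 11 (3E)-4-methyl-5-(PMB-oxy)pent-3-en-1-ol
Product: 12 (3E)-4-methyl-5-(PMB-oxy)pent-3-enal
Conditions: TEMPO (10 mol%), PhI(OAc)2 (1.1 equiv), CH2Cl2, 0 °C → rt; used crude
Reagents that add atoms: none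
Why: TEMPO oxidation under non-basic conditions should give the β,γ-unsaturated aldehyde without moving the alkene into conjugation.

Step 8
Reactants: 13 1,3-dithiane; 14 (5R)-5-(Men-oxy)furan-2(5H)-one; 12 (3E)-4-methyl-5-(PMB-oxy)pent-3-enal
Product: 17 (3S,4R,5R)-4-(1,3-dithian-2-yl)-3-[(3E)-1-hydroxy-4-methyl-5-(PMB-oxy)pent-3-en-1-yl]-5-(Men-oxy)dihydrofuran-2(3H)-one (both carbinol epimers), via 2-lithio-1,3-dithiane 15 (not isolated), via lithium enolate 16 (not isolated)
Conditions: 13, n-BuLi, THF, −30 °C; 14, THF–DMPU, −78 °C; 12, −78 °C; AcOH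
Reagents that add atoms: none
Why: Tandem conjugate addition–aldol reaction, in which the lithiated dithiane adds to the β-carbon (C9) anti to the menthyloxy group on the neighbouring acetal carbon, which sets C9, and the lactone enolate is trapped by aldehyde 12 anti to the dithianyl group; both carbinol epimers serve because C7 and C8 become sp2 in step 9.

Step 9
Reactants: 17 aldol adduct
Product: 19 (3E,4R,5R)-4-(1,3-dithian-2-yl)-3-[(3E)-4-methyl-5-(PMB-oxy)pent-3-en-1-ylidene]-5-(Men-oxy)dihydrofuran-2(3H)-one, via mesylate 18 (not isolated)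
Conditions: MsCl, Et3N, CH2Cl2, 0 °C; then DBU, 0 °C → rt (short contact)
Reagents that add atoms: none
Why: Mesylation and E1cB elimination through the lactone enolate should give the thermodynamically preferred E-alkylidene lactone (vinyl hydrogen syn to the carbonyl), which places C6 cis to C9 as the ring-cis C7=C8 alkene requires.

Step 10
Reactants: 19 alkylidene lactone acetal
Product: 20 (2E,3R)-3-(1,3-dithian-2-yl)-2-[(3E)-4-methyl-5-(PMB-oxy)pent-3-en-1-ylidene]butane-1,4-diol
Conditions: iBu2AlH (6 equiv), CH2Cl2, −78 → 0 °C; aq potassium sodium tartrate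
Reagents that add atoms: none
Why: Exhaustive hydride reduction of the lactone acetal, in which the lactol aluminate opens on warming, menthoxide leaves from C10 and both aldehyde groups are reduced as they form, so that the C9 centre is reduced past the aldehyde stage faster than it can enolise.

Step 11
Reactants: 20 diol
Product: 21 2-[(2R,3E,6E)-7-methyl-8-(PMB-oxy)-1-(TBS-oxy)-3-(TBS-oxymethyl)octa-3,6-dien-2-yl]-1,3-dithiane
Conditions: TBSCl (2.5 equiv), imidazole, DMF, rt
Reagents that add atoms: tert-butyl(chloro)dimethylsilane, CC(C)(C)[Si](C)(C)Cl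
Why: Imidazole-mediated silylation of both primary alcohols gives ethers that should last until step 21.

Step 12
Reactants: 21 bis-silyl dithiane
Product: 22 (2R,3E,6E)-7-methyl-8-(PMB-oxy)-2,3-bis(TBS-oxymethyl)octa-3,6-dienal
Conditions: MeI, CaCO3, MeCN–H2O (9:1), rt, dark; used at once without chromatography
Reagents that add atoms: water, O
Why: Alkylative dithiane hydrolysis (S-methylation, ring opening, attack of water) frees the C1 aldehyde under neutral buffered conditions, and because C9–H is now α to the formyl group and allylic the aldehyde is carried on immediately.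

Step 13
Reactants: 22 aldehyde; 23 nitromethane
Product: 25 (1E,3R,4E,7E)-8-methyl-1-nitro-9-(PMB-oxy)-3,4-bis(TBS-oxymethyl)nona-1,4,7-triene, via nitro aldol 24 (not isolated)
Conditions: 23 (as solvent), Et3N (0.2 equiv), 0 °C; concentrate; DCC, CuCl (cat.), Et2O, rt
Reagents that add atoms: none
Why: A Henry reaction with a catalytic amine followed by carbodiimide dehydration of the nitro aldol gives the E-nitroalkene without strong base, and allylic 1,3-strain holds the C9–H bond near the plane of both flanking alkenes, which should slow its removal.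

Step 14
Reactants: 25 nitroalkene; 5 6-methylhept-5-enal
Product: 27 (2S,3R,4R,5E,8E)-9-methyl-2-(4-methylpent-3-en-1-yl)-3-(nitromethyl)-10-(PMB-oxy)-4,5-bis(TBS-oxymethyl)deca-5,8-dien-1-ol, via nitroaldehyde 26 (not isolated)
Conditions: 5 (3 equiv), (R)-2-[diphenyl(trimethylsilyloxy)methyl]pyrrolidine (20 mol%), 4-nitrophenol (20 mol%), toluene, 0 °C; then MeOH, NaBH4, 0 °C
Reagents that add atoms: none
Why: Enamine-catalysed Michael addition of an aldehyde to a nitroalkene, in which the E-enamine of 5, shielded on one face by the diphenyl(silyloxy)methyl group of the (R)-catalyst, attacks C1 through the acyclic synclinal transition state and should give the syn adduct with C11 (S) and C1 (R in 27) under catalyst control, while reduction in the same flask prevents epimerisation at C11.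

Step 15
Reactants: 27 nitro alcohol
Product: 28 (2S,3R,4R,5E,8E)-9-methyl-2-(4-methylpent-3-en-1-yl)-3-(nitromethyl)-10-(PMB-oxy)-4,5-bis(TBS-oxymethyl)deca-5,8-dien-1-yl acetate
Conditions: Ac2O, pyridine, CH2Cl2, 0 °C → rt
Reagents that add atoms: acetic anhydride, CC(=O)OC(C)=O
Why: Acylation of the primary alcohol installs the C18 acetate of the target, and pyridine is too weak a base to form the nitronate.

Step 16
Reactants: 28 nitro acetate
Product: 29 (2S,3R,4R,5E,8E)-10-hydroxy-9-methyl-2-(4-methylpent-3-en-1-yl)-3-(nitromethyl)-4,5-bis(TBS-oxymethyl)deca-5,8-dien-1-yl acetate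
Conditions: DDQ, CH2Cl2–pH 7 buffer, 0 °C
Reagents that add atoms: none
Why: Oxidative cleavage of the 4-methoxybenzyl ether (benzylic hydride abstraction by the quinone, then hydrolysis) frees the C3 allylic alcohol and leaves silyl ethers, acetate and nitro group untouched.

Step 17
Reactants: 29 allylic alcohol
Product: 30 (2S,3R,4R,5E,8E)-10-[(methoxycarbonyl)oxy]-9-methyl-2-(4-methylpent-3-en-1-yl)-3-(nitromethyl)-4,5-bis(TBS-oxymethyl)deca-5,8-dien-1-yl acetate
Conditions: ClCO2Me, pyridine, CH2Cl2, 0 °C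
Reagents that add atoms: methyl chloroformate, COC(=O)Cl
Why: Acylation with the chloroformate turns the allylic alcohol into the methyl carbonate, a leaving group that releases its own base on ionisation.

Step 18
Reactants: 30 nitro allylic carbonate
Product: 31 (2S)-2-[(1R,4E,7E,9R)-4-methyl-2-nitro-8,9-bis(TBS-oxymethyl)cyclonona-4,7-dien-1-yl]-6-methylhept-5-en-1-yl acetate (both C2 epimers)
Conditions: Pd2(dba)3·CHCl3 (5 mol%), dppe (12 mol%), THF, 60 °C, syringe-pump addition (final 2 mM)
Reagents that add atoms: none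
Why: Zerovalent palladium ionises the E-allylic methyl carbonate to a syn π-allylpalladium cation spanning C3–C4–C5, the methoxide set free after loss of CO2 deprotonates the CH2NO2 group, and the soft nitronate attacks the allyl terminus C3 through carbon on the face opposite to palladium. The closest known reaction type is the Tsuji–Trost allylic alkylation of nitroalkanes with allylic carbonates under neutral conditions, together with palladium-mediated medium- and large-ring closures by stabilised carbanions. The nine-membered ring closes by attack at the distal, unsubstituted terminus C3, so that the whole allyl unit becomes endocyclic and the syn complex delivers the E-C4=C5 alkene. The new stereocentre C2 is not under reliable control (kinetic attack, then equilibration through the nitronate) and is removed in step 19. The step needs attack at C3 and not at C5 (which would give a seven-membered ring bearing an isopropenyl group), C- over O-alkylation and ring closure over oligomerisation: the primary terminus and the branched nucleophile favour C3, O-allyl nitronates re-ionise under the catalyst, and the cis C7=C8 alkene together with slow addition at high dilution favours the intramolecular path.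

Step 19
Reactants: 31 2-nitrocyclononadiene
Product: 33 (2S)-2-[(1R,4E,7E,9R)-4-methyl-2-oxo-8,9-bis(TBS-oxymethyl)cyclonona-4,7-dien-1-yl]-6-methylhept-5-en-1-yl acetate, via potassium nitronate 32 (not isolated)
Conditions: KOtBu (1.05 equiv), THF, 0 °C; then aq TiCl3 (4 equiv), NH4OAc (pH 5–6), THF–H2O, 0 °C → rt
Reagents that add atoms: water, O
Why: Reductive Nef reaction, in which the nitronate is reduced by trivalent titanium to the imine that hydrolyses to the ketone in the buffered medium, which should spare the acetate, the silyl ethers, the α-stereocentre C1 and the β,γ-position of the C4=C5 alkene.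

Step 20
Reactants: 33 ring ketone
Product: 34 (2S)-2-[(1R,2S,4E,7E,9R)-2-hydroxy-4-methyl-8,9-bis(TBS-oxymethyl)cyclonona-4,7-dien-1-yl]-6-methylhept-5-en-1-yl acetate
Conditions: LiBH(s-Bu)3 (1.2 equiv), THF, −78 °C; H2O
Reagents that add atoms: none
Why: Ketone reduction by a bulky trialkylborohydride, whose hydride should approach C2 from the ring face opposite to the branched C1 side chain and so place the hydroxyl cis to that chain (2S), while the acetate survives at −78 °C.

Step 21
Reactants: 34 bis-silyl alcohol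
Product: 35 (2S)-2-[(1R,2S,4E,7E,9R)-2-hydroxy-8,9-bis(hydroxymethyl)-4-methylcyclonona-4,7-dien-1-yl]-6-methylhept-5-en-1-yl acetate
Conditions: HF·pyridine, pyridine, THF, 0 °C → rt
Reagents that add atoms: none
Why: Fluoride-mediated cleavage removes both primary silyl ethers under buffered conditions that leave the acetate and the alkenes intact.

Step 22
Reactants: 35 triol
Product: 36 (2S)-2-[(1R,2S,4E,7E,9R)-8,9-diformyl-2-hydroxy-4-methylcyclonona-4,7-dien-1-yl]-6-methylhept-5-en-1-yl acetate (target)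
Conditions: TEMPO (20 mol%), PhI(OAc)2 (2.4 equiv), CH2Cl2, 0 °C → rt
Reagents that add atoms: none
Why: TEMPO/PhI(OAc)2 oxidation is selective for primary over hindered secondary alcohols and is non-basic, so both CH2OH groups should become CHO while the C2 hydroxyl, the epimerisable C9 centre and the skipped diene are kept, and lactol formation between C2–OH and C10 is disfavoured by their trans arrangement on the ring.

**Compound list**

1 | 5-bromo-2-methylpent-2-ene | CC(C)=CCCBr | starting material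
2 | oxirane | C1CO1 | starting material
3 | (4-methylpent-3-en-1-yl)magnesium bromide | CC(C)=CCC[Mg]Br | intermediate (not isolated)
4 | 6-methylhept-5-en-1-ol | CC(C)=CCCCCO | intermediate
5 | 6-methylhept-5-enal | CC(C)=CCCCC=O | intermediate
6 | 3-{[tert-butyl(dimethyl)silyl]oxy}propanal | O=CCCO[Si](C)(C)C(C)(C)C | starting material
7 | ethyl 2-(triphenylphosphoranylidene)propanoate | CCOC(=O)C(C)=P(c1ccccc1)(c1ccccc1)c1ccccc1 | starting material
8 | ethyl (2E)-2-methyl-5-(TBS-oxy)pent-2-enoate | CCOC(=O)/C(C)=C/CCO[Si](C)(C)C(C)(C)C | intermediate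
9 | (2E)-2-methyl-5-(TBS-oxy)pent-2-en-1-ol | OC/C(C)=C/CCO[Si](C)(C)C(C)(C)C | intermediate
10 | (3E)-4-methyl-5-(PMB-oxy)pent-3-en-1-yl TBS ether | COc1ccc(COC/C(C)=C/CCO[Si](C)(C)C(C)(C)C)cc1 | intermediate
11 | (3E)-4-methyl-5-(PMB-oxy)pent-3-en-1-ol | COc1ccc(COC/C(C)=C/CCO)cc1 | intermediate
12 | (3E)-4-methyl-5-(PMB-oxy)pent-3-enal | COc1ccc(COC/C(C)=C/CC=O)cc1 | intermediate
13 | 1,3-dithiane | C1CSCSC1 | starting material
14 | (5R)-5-{[(1R,2S,5R)-5-methyl-2-(propan-2-yl)cyclohexyl]oxy}furan-2(5H)-one | O=C1C=C[C@H](O[C@@H]2C[C@H](C)CC[C@H]2C(C)C)O1 | starting material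
15 | 2-lithio-1,3-dithiane | [Li]C1SCCCS1 | intermediate (not isolated)
16 | lithium enolate of (4R,5R)-4-(1,3-dithian-2-yl)-5-(Men-oxy)dihydrofuran-2(3H)-one | [Li]OC1=C[C@@H](C2SCCCS2)[C@H](O[C@@H]2C[C@H](C)CC[C@H]2C(C)C)O1 | intermediate (not isolated)
17 | (3S,4R,5R)-4-(1,3-dithian-2-yl)-3-[(3E)-1-hydroxy-4-methyl-5-(PMB-oxy)pent-3-en-1-yl]-5-(Men-oxy)dihydrofuran-2(3H)-one, both carbinol epimers | O=C1O[C@@H](O[C@@H]2C[C@H](C)CC[C@H]2C(C)C)[C@H](C2SCCCS2)[C@H]1C(O)C/C=C(\C)COCc1ccc(OC)cc1 | intermediate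
18 | methanesulfonate of 17 | O=C1O[C@@H](O[C@@H]2C[C@H](C)CC[C@H]2C(C)C)[C@H](C2SCCCS2)[C@H]1C(OS(C)(=O)=O)C/C=C(\C)COCc1ccc(OC)cc1 | intermediate (not isolated)
19 | (3E,4R,5R)-4-(1,3-dithian-2-yl)-3-[(3E)-4-methyl-5-(PMB-oxy)pent-3-en-1-ylidene]-5-(Men-oxy)dihydrofuran-2(3H)-one | O=C1O[C@@H](O[C@@H]2C[C@H](C)CC[C@H]2C(C)C)[C@H](C2SCCCS2)/C1=C\C/C=C(\C)COCc1ccc(OC)cc1 | intermediate
20 | (2E,3R)-3-(1,3-dithian-2-yl)-2-[(3E)-4-methyl-5-(PMB-oxy)pent-3-en-1-ylidene]butane-1,4-diol | OC[C@H](C1SCCCS1)/C(CO)=C\C/C=C(\C)COCc1ccc(OC)cc1 | intermediate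
21 | 2-[(2R,3E,6E)-7-methyl-8-(PMB-oxy)-1-(TBS-oxy)-3-(TBS-oxymethyl)octa-3,6-dien-2-yl]-1,3-dithiane | CC(C)(C)[Si](C)(C)OC[C@H](C1SCCCS1)/C(CO[Si](C)(C)C(C)(C)C)=C\C/C=C(\C)COCc1ccc(OC)cc1 | intermediate
22 | (2R,3E,6E)-7-methyl-8-(PMB-oxy)-2,3-bis(TBS-oxymethyl)octa-3,6-dienal | O=C[C@@H](CO[Si](C)(C)C(C)(C)C)/C(CO[Si](C)(C)C(C)(C)C)=C\C/C=C(\C)COCc1ccc(OC)cc1 | intermediate
23 | nitromethane | C[N+](=O)[O-] | starting material
24 | (3R,4E,7E)-8-methyl-1-nitro-9-(PMB-oxy)-3,4-bis(TBS-oxymethyl)nona-4,7-dien-2-ol, both carbinol epimers | [O-][N+](=O)CC(O)[C@@H](CO[Si](C)(C)C(C)(C)C)/C(CO[Si](C)(C)C(C)(C)C)=C\C/C=C(\C)COCc1ccc(OC)cc1 | intermediate (not isolated)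
25 | (1E,3R,4E,7E)-8-methyl-1-nitro-9-(PMB-oxy)-3,4-bis(TBS-oxymethyl)nona-1,4,7-triene | [O-][N+](=O)/C=C/[C@@H](CO[Si](C)(C)C(C)(C)C)/C(CO[Si](C)(C)C(C)(C)C)=C\C/C=C(\C)COCc1ccc(OC)cc1 | intermediate
26 | (2S,3S,4R,5E,8E)-9-methyl-2-(4-methylpent-3-en-1-yl)-3-(nitromethyl)-10-(PMB-oxy)-4,5-bis(TBS-oxymethyl)deca-5,8-dienal | O=C[C@@H](CCC=C(C)C)[C@@H](C[N+](=O)[O-])[C@@H](CO[Si](C)(C)C(C)(C)C)/C(CO[Si](C)(C)C(C)(C)C)=C\C/C=C(\C)COCc1ccc(OC)cc1 | intermediate (not isolated)
27 | (2S,3R,4R,5E,8E)-9-methyl-2-(4-methylpent-3-en-1-yl)-3-(nitromethyl)-10-(PMB-oxy)-4,5-bis(TBS-oxymethyl)deca-5,8-dien-1-ol | OC[C@@H](CCC=C(C)C)[C@@H](C[N+](=O)[O-])[C@@H](CO[Si](C)(C)C(C)(C)C)/C(CO[Si](C)(C)C(C)(C)C)=C\C/C=C(\C)COCc1ccc(OC)cc1 | intermediate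
28 | (2S,3R,4R,5E,8E)-9-methyl-2-(4-methylpent-3-en-1-yl)-3-(nitromethyl)-10-(PMB-oxy)-4,5-bis(TBS-oxymethyl)deca-5,8-dien-1-yl acetate | CC(=O)OC[C@@H](CCC=C(C)C)[C@@H](C[N+](=O)[O-])[C@@H](CO[Si](C)(C)C(C)(C)C)/C(CO[Si](C)(C)C(C)(C)C)=C\C/C=C(\C)COCc1ccc(OC)cc1 | intermediate
29 | (2S,3R,4R,5E,8E)-10-hydroxy-9-methyl-2-(4-methylpent-3-en-1-yl)-3-(nitromethyl)-4,5-bis(TBS-oxymethyl)deca-5,8-dien-1-yl acetate | CC(=O)OC[C@@H](CCC=C(C)C)[C@@H](C[N+](=O)[O-])[C@@H](CO[Si](C)(C)C(C)(C)C)/C(CO[Si](C)(C)C(C)(C)C)=C\C/C=C(\C)CO | intermediate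
30 | (2S,3R,4R,5E,8E)-10-[(methoxycarbonyl)oxy]-9-methyl-2-(4-methylpent-3-en-1-yl)-3-(nitromethyl)-4,5-bis(TBS-oxymethyl)deca-5,8-dien-1-yl acetate | CC(=O)OC[C@@H](CCC=C(C)C)[C@@H](C[N+](=O)[O-])[C@@H](CO[Si](C)(C)C(C)(C)C)/C(CO[Si](C)(C)C(C)(C)C)=C\C/C=C(\C)COC(=O)OC | intermediate
31 | (2S)-2-[(1R,4E,7E,9R)-4-methyl-2-nitro-8,9-bis(TBS-oxymethyl)cyclonona-4,7-dien-1-yl]-6-methylhept-5-en-1-yl acetate, both C2 epimers | CC(=O)OC[C@@H](CCC=C(C)C)[C@H]1C([N+](=O)[O-])C/C(C)=C/C/C=C(/CO[Si](C)(C)C(C)(C)C)[C@@H]1CO[Si](C)(C)C(C)(C)C | intermediate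
32 | potassium nitronate of 31 | CC(=O)OC[C@@H](CCC=C(C)C)[C@H]1C(=[N+]([O-])[O-])C/C(C)=C/C/C=C(/CO[Si](C)(C)C(C)(C)C)[C@@H]1CO[Si](C)(C)C(C)(C)C.[K+] | intermediate (not isolated)
33 | (2S)-2-[(1R,4E,7E,9R)-4-methyl-2-oxo-8,9-bis(TBS-oxymethyl)cyclonona-4,7-dien-1-yl]-6-methylhept-5-en-1-yl acetate | CC(=O)OC[C@@H](CCC=C(C)C)[C@H]1C(=O)C/C(C)=C/C/C=C(/CO[Si](C)(C)C(C)(C)C)[C@@H]1CO[Si](C)(C)C(C)(C)C | intermediate
34 | (2S)-2-[(1R,2S,4E,7E,9R)-2-hydroxy-4-methyl-8,9-bis(TBS-oxymethyl)cyclonona-4,7-dien-1-yl]-6-methylhept-5-en-1-yl acetate | CC(=O)OC[C@@H](CCC=C(C)C)[C@H]1[C@@H](O)C/C(C)=C/C/C=C(/CO[Si](C)(C)C(C)(C)C)[C@@H]1CO[Si](C)(C)C(C)(C)C | intermediate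
35 | (2S)-2-[(1R,2S,4E,7E,9R)-2-hydroxy-8,9-bis(hydroxymethyl)-4-methylcyclonona-4,7-dien-1-yl]-6-methylhept-5-en-1-yl acetate | CC(=O)OC[C@@H](CCC=C(C)C)[C@H]1[C@@H](O)C/C(C)=C/C/C=C(/CO)[C@@H]1CO | intermediate
36 | (2S)-2-[(1R,2S,4E,7E,9R)-8,9-diformyl-2-hydroxy-4-methylcyclonona-4,7-dien-1-yl]-6-methylhept-5-en-1-yl acetate | CC(=O)OC[C@@H](CCC=C(C)C)[C@H]1[C@@H](O)C/C(C)=C/C/C=C(/C=O)[C@@H]1C=O | target

**Step count**

Total steps: 22.
Longest linear sequence: 20 steps (steps 3–7, then steps 8–22).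

**Steps most likely to fail**

Step 18 (ring closure). The nitronate may attack the proximal allyl terminus C5 and give a seven-membered ring, or attack a second molecule and give oligomers, or the allyl complex may lose a proton to a triene. The fallback pairs the nitronate with an aldehyde instead of an allyl cation, so that C3 is the only electrophilic carbon. It sets out from allylic alcohol 29: MnO2 oxidation should give the E-enal F1. An intramolecular Henry reaction at high dilution (catalytic tetramethylguanidine, THF) should then close the C2–C3 bond to the cyclic β-nitro alcohol F2. Dehydration (DCC, CuCl) should give the cyclic nitrodiene F3, and conjugate reduction at C3 with NaBH4 comes back to the route at nitro compound 31.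

Step 14 (Michael addition). Addition to the hindered β-carbon may be slow enough for the amine to remove the C9 proton, which would epimerise C9 or move the nitroalkene out of conjugation; the catalyst and the C9 centre may also be mismatched and erode facial selectivity. The fallback replaces amine catalysis by an auxiliary-bound titanium enolate under Lewis-acidic conditions. It sets out from aldehyde 5, which is oxidised (NaClO2, NaH2PO4, 2-methylbut-2-ene) to 6-methylhept-5-enoic acid F4. This is joined (pivaloyl chloride, Et3N, then lithiated (R)-4-benzyloxazolidin-2-one) to the N-acyloxazolidinone F5. Its chlorotitanium enolate (TiCl4, iPr2NEt, CH2Cl2, −78 °C) should add to nitroalkene 25 on the face opposite to the benzyl group and give the Michael adduct F6. The C11 configuration follows the known sense of this auxiliary; the C1 configuration would have to be confirmed. Reductive removal of the auxiliary with LiBH4 comes back to the route at nitro alcohol 27.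

Step 20 (ketone reduction). Hydride may be delivered to the other face of the flexible ring ketone, giving poor or reversed facial selectivity. The fallback corrects C2 by inversion instead of by direct reduction. It sets out from ketone 33: reduction with a small hydride (NaBH4, CeCl3, MeOH), or whichever reagent favours the other face, would give the 2R alcohol F7. Mitsunobu inversion with chloroacetic acid (PPh3, diisopropyl azodicarboxylate) should give the 2S chloroacetate F8. Thiourea (NaHCO3, EtOH) removes the chloroacetyl group without touching the acetate and comes back to the route at alcohol 34.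

**Further compounds**

F1 | step 18 | (2S,3R,4R,5E,8E)-9-methyl-2-(4-methylpent-3-en-1-yl)-3-(nitromethyl)-10-oxo-4,5-bis(TBS-oxymethyl)deca-5,8-dien-1-yl acetate | CC(=O)OC[C@@H](CCC=C(C)C)[C@@H](C[N+](=O)[O-])[C@@H](CO[Si](C)(C)C(C)(C)C)/C(CO[Si](C)(C)C(C)(C)C)=C\C/C=C(\C)C=O
F2 | step 18 | (2S)-2-[(1R,4E,7E,9R)-3-hydroxy-4-methyl-2-nitro-8,9-bis(TBS-oxymethyl)cyclonona-4,7-dien-1-yl]-6-methylhept-5-en-1-yl acetate, epimers at C2 and C3 | CC(=O)OC[C@@H](CCC=C(C)C)[C@H]1C([N+](=O)[O-])C(O)/C(C)=C/C/C=C(/CO[Si](C)(C)C(C)(C)C)[C@@H]1CO[Si](C)(C)C(C)(C)C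
F3 | step 18 | (2S)-2-[(1R,4E,7E,9R)-4-methyl-2-nitro-8,9-bis(TBS-oxymethyl)cyclonona-2,4,7-trien-1-yl]-6-methylhept-5-en-1-yl acetate | CC(=O)OC[C@@H](CCC=C(C)C)[C@H]1C([N+](=O)[O-])=C/C(C)=C/C/C=C(/CO[Si](C)(C)C(C)(C)C)[C@@H]1CO[Si](C)(C)C(C)(C)C
F4 | step 14 | 6-methylhept-5-enoic acid | CC(C)=CCCCC(=O)O
F5 | step 14 | (4R)-4-benzyl-3-(6-methylhept-5-enoyl)-1,3-oxazolidin-2-one | CC(C)=CCCCC(=O)N1[C@H](Cc2ccccc2)COC1=O
F6 | step 14 | (4R)-4-benzyl-3-[(2S,3S,4R,5E,8E)-9-methyl-2-(4-methylpent-3-en-1-yl)-3-(nitromethyl)-10-(PMB-oxy)-4,5-bis(TBS-oxymethyl)deca-5,8-dienoyl]-1,3-oxazolidin-2-one | O=C1OC[C@@H](Cc2ccccc2)N1C(=O)[C@@H](CCC=C(C)C)[C@@H](C[N+](=O)[O-])[C@@H](CO[Si](C)(C)C(C)(C)C)/C(CO[Si](C)(C)C(C)(C)C)=C\C/C=C(\C)COCc1ccc(OC)cc1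
F7 | step 20 | (2S)-2-[(1R,2R,4E,7E,9R)-2-hydroxy-4-methyl-8,9-bis(TBS-oxymethyl)cyclonona-4,7-dien-1-yl]-6-methylhept-5-en-1-yl acetate | CC(=O)OC[C@@H](CCC=C(C)C)[C@H]1[C@H](O)C/C(C)=C/C/C=C(/CO[Si](C)(C)C(C)(C)C)[C@@H]1CO[Si](C)(C)C(C)(C)C
F8 | step 20 | (2S)-2-[(1R,2S,4E,7E,9R)-2-[(chloroacetyl)oxy]-4-methyl-8,9-bis(TBS-oxymethyl)cyclonona-4,7-dien-1-yl]-6-methylhept-5-en-1-yl acetate | CC(=O)OC[C@@H](CCC=C(C)C)[C@H]1[C@@H](OC(=O)CCl)C/C(C)=C/C/C=C(/CO[Si](C)(C)C(C)(C)C)[C@@H]1CO[Si](C)(C)C(C)(C)C
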